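## Analysis of the target

The target (21) is a (2S)-flavanone: aromatic ring A is fused to the pyranone ring C, and C2 carries ring B, a 4-hydroxy-3-prenylphenyl group. C2 is the only stereocentre. It is benzylic, bonded to O1 and β to the C4 carbonyl, so ring C can open by β-elimination and racemise; a free 4'-phenoxide makes this especially easy. Ring A is fully differentiated: 5-OH (hydrogen-bonded to C4=O), prenyl at C6, 7-OH, and hydrogen at C8. Both prenyl alkenes sit ortho to phenols and cyclise to chromans under acid, so strong acid, strong base and oxidants are all unwelcome late in the route. The real difficulty is regiochemical: C6 and C8 of a 5,7-dioxygenated flavanone are both nucleophilic, so prenylation of a finished ring A gives 6/8 mixtures and O-alkylation. The strategy rests on the contiguous array C4a–C5(OH)–C6(prenyl)–C7(O)–C8(H)–C8a. A vinylketene and a prenyl-bearing 1-siloxyalkyne assemble exactly this pattern: C5 from the ketene carbonyl, C6 and C7 from the alkyne, and C8a/C4a from an enone that already holds O1 and the configured C2.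

## Retrosynthetic reasoning

**21 ⇒ 20.** The last operation is only the cleavage of two O–Si bonds, at O7 and O4'. Both silyl groups leave with buffered fluoride, so the end game needs neither the acid that would cyclise the prenyl groups nor the base that would open ring C. The 5-hydroxyl stays free in 20 because the ring-forming step delivers it as the chelated phenol.

**20 ⇒ 11 + 15.** Ring A is taken apart completely by cutting C4a–C5, C5–C6, C7–C8 and C8–C8a. This leaves diazo ketone 11 (O1, C2, C3, C4, C4a, C8a, with C5 and C8 as the diazoacetyl carbons) and siloxyalkyne 15 (C6 with its prenyl group, C7 with its oxygen). The cut is made here and not at the aryl–prenyl bond because the prenyl position then follows from how two polarised partners join, not from the relative nucleophilicity of C6 and C8. Ring C is kept intact as a dihydropyranone, so O1 is already distinguished from the other ring A oxygens and C2 is already set. Forward, 11 must rearrange to vinylketene 16, add 15 with the prenyl-bearing carbon on the ketene carbonyl carbon (17), open to 18 and close onto C4a (19, then 20), all without touching C2.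

**15 ⇒ 12.** The C≡C–O unit is traced to the ester carbonyl of 12 plus one carbon. Ynolate 14, silylated on oxygen, arises from dibromo enolate 13 by halogen–metal exchange and a 1,2-shift. The prenyl group thus enters as a simple commercial ester, and one flask delivers the ynol ether.

**11 ⇒ 9.** The bond between the ketone carbon and the diazo carbon is cut: acid chloride 10, made from acid 9, acylates a one-carbon diazoalkane. Working at the acid level avoids enolate chemistry on the pyranone, whose C3 enolate would expel O1.

**9 ⇒ 8 ⇒ 4 + 6.** After the acid/ester interchange, the dihydropyranone is cut at C2–C3 and at O1–C6 (pyranone numbering; O1–C8a of the flavanone). This separates aldehyde 4 (ring B plus C2) from diene 6, a five-carbon 2,4-dioxo ester synthon. Forward, a catalyst-controlled vinylogous aldol addition sets C2 in 7, and the new hydroxyl closes onto the ketone next to the ester with dehydration. An aryl aldehyde is a classical substrate for such an addition, which is why C2 is set here and not on a finished flavanone.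

**6 ⇒ 5; 4 ⇒ 3 ⇒ 1 + 2.** Diene 6 is the double silyl enol ether of 5. Aldehyde 4 is the silyl ether of 3, whose aryl–prenyl bond is cut to phenol 1 and bromide 2. C-prenylation is unambiguous here because the para position is occupied and the two ortho positions are equivalent.

## Alternatives that were turned down

**Alternative 1:** Both aryl–prenyl bonds (C6–C1'' and C3'–C1''') are cut back to aryl 1,1-dimethylallyl ethers. The forward key step heats the bis-ether A2, and two aromatic Claisen shifts give the diprenyl flavanone A1 with the 5- and 4'-hydroxyls set free.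
- For: the shift from O5 can only end at C6, because the other ortho position is C4a. Regiochemistry is therefore secured by structure, as well as in the chosen route. The key step is a classical reaction and no ring has to be built, so from an enantiopure flavanone this plan is at least as short.
- Against: A2 needs tertiary allyl ethers at the chelated, hindered 5-OH and at 4'-OH, made under basic alkylation conditions that open ring C. Heating a flavanone whose 4'-phenol is being liberated invites racemisation at C2. C2 itself must come from a separate asymmetric synthesis. The acetal at O7 must finally be removed with acid while the 6-prenyl group sits between two free phenols, which favours chroman formation.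
- Comparison: the route through 11 and 15 is longer in ring construction. In exchange it sets C2 before any phenol is free, never heats a free 4'-phenol, and ends with fluoride only.

**Alternative 2:** Ring C is cut at O1–C2 and C3–C4, giving salicylaldehyde A4 and styrene A5. A confined chiral Brønsted acid and an orthoester convert A4 into the methoxy ortho-quinone methide A6, which adds A5 in an oxa-[4+2] to give the 4-methoxyflavan A3 and sets C2.
- For: the step is catalytic, convergent, closes ring C and sets C2 at once. On this point it is stronger than the chosen route, where C2 and ring C come from an aldol addition and a separate cyclisation.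
- Against: the 6- versus 8-prenyl problem is only moved into the synthesis of A4, which needs three phloroglucinol oxygens told apart and the prenyl group placed between two of them. The prenyl alkenes of A4 and A5 are electron-rich trisubstituted olefins that compete with the styrene for A6 and are protonated by the strong acid. A3 is at the wrong oxidation level at C4, so ether hydrolysis and a benzylic oxidation next to two prenyl groups must follow before three silyl ethers are removed.
- Comparison: the chosen route keeps all acid away from the prenyl groups, has C4 as a ketone from the start, and derives the ring A pattern from the way 16 and 15 combine.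

**Alternative 3:** Ring C is cut at O1–C8a and C4–C4a. A fluoride source converts silyl triflate A8 into aryne A10; the alkoxide of hydroxy ester A9 adds at C8a, and the C4a carbanion acylates on the ester to give flavanone A7.
- For: the regiochemistry of the addition is favourable, since the oxygen substituent at C5 directs the nucleophile to the remote aryne carbon C8a and leaves the anion at C4a. A9 is accessible by reliable asymmetric reduction, which is a safer source of C2 than the aldol addition used here. The plan is convergent.
- Against: A8 is a pentasubstituted benzene whose preparation contains the same regiochemical problem and several steps. A secondary benzylic alkoxide is a poor aryne partner: retro-aldol cleavage of A9 and protonation of the aryl anion before ring closure both compete. Under basic fluoride, A7 can open by β-elimination and lose its configuration. Three acetal ethers must finally be removed with acid next to the prenyl groups.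
- Comparison: the chosen route spends its steps on 11 and not on an aryne precursor, forms ring A under neutral conditions, and ends with a buffered fluoride deprotection.

Key step: step 8

Abbreviations: prenyl = 3-methylbut-2-enyl; TIPS = triisopropylsilyl; Ar = 3-prenyl-4-(triisopropylsilyloxy)phenyl.

Assumption: Ti(OiPr)4/(S)-BINOL is taken to direct addition to the Si face of aldehyde 4, the usual sense of this catalyst with aryl aldehydes; diene 6 is drawn as its (2Z) isomer, a geometry that is lost in step 4.

## Route

Step 1
Reactants: 1 4-hydroxybenzaldehyde; 2 prenyl bromide (1-bromo-3-methylbut-2-ene)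
Product: 3 4-hydroxy-3-(3-methylbut-2-enyl)benzaldehyde
Conditions: KOH (10% aq), rt
Reagents that add atoms: none
Why: C-alkylation of an ambident phenoxide: in water the phenoxide oxygen is hydrogen-bonded, so a useful share of 2 should be taken up at the ortho carbon (para is blocked by the formyl group); the O-prenyl ether and the 3,5-diprenyl compound are the expected by-products and are removed by chromatography at this cheap first stage.

Step 2
Reactants: 3 4-hydroxy-3-(3-methylbut-2-enyl)benzaldehyde
Product: 4 3-(3-methylbut-2-enyl)-4-(triisopropylsilyloxy)benzaldehyde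
Conditions: TIPSCl, imidazole, DMF, rt
Reagents that add atoms: chlorotriisopropylsilane, CC(C)[Si](Cl)(C(C)C)C(C)C
Why: Silyl ether formation at a phenol; the TIPS group is chosen because it should survive the Lewis acid, the tin hydroxide, the acid chloride chemistry, light and heat, and because it leaves with the same reagent as the silyl group that the alkyne brings to O7.

Step 3
Reactants: 5 ethyl 2,4-dioxopentanoate
Product: 6 ethyl (2Z)-2,4-bis(trimethylsilyloxy)penta-2,4-dienoate
Conditions: Me3SiOTf (2.2 equiv), Et3N (2.5 equiv), Et2O, 0 °C to rt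
Reagents that add atoms: trimethylsilyl trifluoromethanesulfonate, C[Si](C)(C)OS(=O)(=O)C(F)(F)F
Why: Double soft enolisation and O-silylation of a 1,3-dicarbonyl compound: the first silyl group caps the enol that 5 already is, the second follows deprotonation of the methyl group, giving the 2-silyloxydiene whose CH2 terminus is the nucleophile of step 4.

Step 4
Reactants: 4 3-(3-methylbut-2-enyl)-4-(triisopropylsilyloxy)benzaldehyde; 6 ethyl (2Z)-2,4-bis(trimethylsilyloxy)penta-2,4-dienoate
Product: 8 ethyl (2S)-2-Ar-4-oxo-3,4-dihydro-2H-pyran-6-carboxylate, via hydroxy diketo ester 7 (not isolated)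
Conditions: Ti(OiPr)4 (10 mol %), (S)-BINOL (10 mol %), 4 Å MS, THF, −78 °C to rt; 1 M HCl, THF, 0 °C; PPTS (cat.), PhMe, 50 °C
Reagents that add atoms: none
Why: Catalytic enantioselective vinylogous Mukaiyama aldol addition followed by acid-catalysed hemiketalisation and dehydration, the stepwise equivalent of a hetero-Diels–Alder reaction: the chiral titanium complex binds the aldehyde and the CH2 terminus of 6 should add to the Si face, giving (S) at the carbinol carbon of 7, which becomes C2. The hydroxyl of 7 then adds to the ketone next to the ester and the hemiketal dehydrates to the vinylogous ester 8; only mild acid is used so that neither the prenyl alkene nor the electron-rich benzylic C–O bond is ionised.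

Step 5
Reactants: 8 ethyl (2S)-2-Ar-4-oxo-3,4-dihydro-2H-pyran-6-carboxylate
Product: 9 (2S)-2-Ar-4-oxo-3,4-dihydro-2H-pyran-6-carboxylic acid
Conditions: Me3SnOH, ClCH2CH2Cl, 70 °C; 5% aq HCl work-up
Reagents that add atoms: trimethyltin hydroxide, C[Sn](C)(C)O
Why: Near-neutral tin-mediated ester hydrolysis: hydroxide is delivered to the activated 2-alkoxyacrylate ester without free base, so conjugate addition at pyranone C6 and enolisation at C3 (which would open ring C by β-elimination and erase C2) should not compete, and the aryl silyl ether stays in place.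

Step 6
Reactants: 9 (2S)-2-Ar-4-oxo-3,4-dihydro-2H-pyran-6-carboxylic acid
Product: 11 2-diazo-1-[(2S)-2-Ar-4-oxo-3,4-dihydro-2H-pyran-6-yl]ethan-1-one, via acid chloride 10 (not isolated)
Conditions: Me2C=C(Cl)NMe2 (Ghosez's reagent), CH2Cl2, 0 °C to rt; CH2N2 (3 equiv), Et2O, −10 to 0 °C, dark
Reagents that add atoms: diazomethane, C=[N+]=[N-]; 1-chloro-N,N,2-trimethylprop-1-en-1-amine, CC(C)=C(Cl)N(C)C (chlorine of 10 only)
Why: Arndt–Eistert-type acylation of diazomethane: the chloroenamine makes 10 without releasing HCl, so the prenyl group is not hydrochlorinated, and excess diazomethane is acylated at carbon and takes up the HCl as chloromethane. At −10 °C acylation should be much faster than dipolar cycloaddition to the trisubstituted, alkoxy-bearing C5=C6 bond of the pyranone, and the excess is purged as soon as 10 is consumed.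

Step 7
Reactants: 12 ethyl 4-methylpent-3-enoate
Product: 15 triisopropyl[(5-methylhex-4-en-1-yn-1-yl)oxy]silane, via dibromo enolate 13 (not isolated), via lithium ynolate 14 (not isolated)
Conditions: CH2Br2, LiTMP, THF, −78 °C; LiN(SiMe3)2, −78 to −20 °C; n-BuLi, −78 °C to rt; TIPSCl, −78 to 0 °C
Reagents that add atoms: dibromomethane, BrCBr; chlorotriisopropylsilane, CC(C)[Si](Cl)(C(C)C)C(C)C
Why: Kowalski ester homologation stopped at the ynolate: LiCHBr2 adds to the ester, the adduct collapses and is deprotonated to enolate 13, bromine–lithium exchange and 1,2-shift of the prenyl group with loss of LiBr give ynolate 14, and the bulky chlorosilane silylates it on oxygen.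

Step 8
Reactants: 11 2-diazo-1-[(2S)-2-Ar-4-oxo-3,4-dihydro-2H-pyran-6-yl]ethan-1-one; 15 triisopropyl[(5-methylhex-4-en-1-yn-1-yl)oxy]silane
Product: 20 (2S)-2-Ar-5-hydroxy-6-(3-methylbut-2-enyl)-7-(triisopropylsilyloxy)-2,3-dihydro-4H-chromen-4-one, via vinylketene 16 (not isolated), via vinylcyclobutenone 17 (not isolated), via dienylketene 18 (not isolated), via cyclohexadienone 19 (not isolated)
Conditions: 15 (2 equiv), hν (420 nm LED), degassed ClCH2CH2Cl, rt; then 80 °C
Reagents that add atoms: none
Why: This is the Danheiser benzannulation in its photochemical Wolff variant (α'-diazo enone plus 1-siloxyalkyne), applied to a vinylketene carried by a dihydropyranone. Light absorbed in the long-wavelength band of the diazo ketone expels N2 and pyranone C6 (future C8a) migrates to the diazo carbon (future C8), which forms C8–C8a and gives vinylketene 16, whose carbonyl carbon is the future C5. A [2+2] cycloaddition of the ketene C=C with 15 gives vinylcyclobutenone 17 and forms C5–C6 and C7–C8; on heating, 17 opens reversibly (conrotatory 4π) to dienylketene 18. Ring A closes by thermal disrotatory 6π electrocyclisation of 18, in which the ketene carbon C5 bonds to C4a, and the resulting dienone 19 enolises at once to the chelated phenol 20. No stereocentre is created: the sp3 carbons of 17 and 19 are transient, and C2 is a spectator with no acid or base present to epimerise it. The step needs regioselectivity in the cycloaddition, and the polarisation of the ynol ether should secure it: its nucleophilic carbon, remote from oxygen and bearing the prenyl group, attacks the electrophilic ketene carbonyl carbon, so prenyl ends at C6 between O5 and O7 and C8 keeps its hydrogen. It also needs selective excitation, which 420 nm light is meant to secure, since there only the diazo ketone should absorb and the ring C enone, 17 and 20 are not excited. Only the isomer of 18 with C8a cis to the ketene arm can cyclise, and the reversible ring opening feeds that isomer.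

Step 9
Reactants: 20 (2S)-2-Ar-5-hydroxy-6-(3-methylbut-2-enyl)-7-(triisopropylsilyloxy)-2,3-dihydro-4H-chromen-4-one
Product: 21 target
Conditions: Bu4NF, AcOH (1:1, 3 equiv), THF, 0 °C
Reagents that add atoms: none
Why: Fluoride cleavage of two aryl silyl ethers; acetic acid protonates each phenoxide as it forms, so the 4'-phenoxide that would open ring C and racemise C2 does not build up, and no acid strong enough to cyclise the prenyl groups onto the neighbouring phenols is present.

## Compound list

1 | 4-hydroxybenzaldehyde | O=Cc1ccc(O)cc1 | starting material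
2 | prenyl bromide (1-bromo-3-methylbut-2-ene) | CC(C)=CCBr | starting material
3 | 4-hydroxy-3-(3-methylbut-2-enyl)benzaldehyde | CC(C)=CCc1cc(C=O)ccc1O | intermediate
4 | 3-(3-methylbut-2-enyl)-4-(triisopropylsilyloxy)benzaldehyde | CC(C)=CCc1cc(C=O)ccc1O[Si](C(C)C)(C(C)C)C(C)C | intermediate
5 | ethyl 2,4-dioxopentanoate | CCOC(=O)C(=O)CC(C)=O | starting material
6 | ethyl (2Z)-2,4-bis(trimethylsilyloxy)penta-2,4-dienoate | CCOC(=O)/C(O[Si](C)(C)C)=C/C(=C)O[Si](C)(C)C | intermediate
7 | ethyl (6S)-6-Ar-6-hydroxy-2,4-dioxohexanoate | CC(C)=CCc1cc([C@@H](O)CC(=O)CC(=O)C(=O)OCC)ccc1O[Si](C(C)C)(C(C)C)C(C)C | intermediate (not isolated)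
8 | ethyl (2S)-2-Ar-4-oxo-3,4-dihydro-2H-pyran-6-carboxylate | CC(C)=CCc1cc([C@@H]2CC(=O)C=C(C(=O)OCC)O2)ccc1O[Si](C(C)C)(C(C)C)C(C)C | intermediate
9 | (2S)-2-Ar-4-oxo-3,4-dihydro-2H-pyran-6-carboxylic acid | CC(C)=CCc1cc([C@@H]2CC(=O)C=C(C(=O)O)O2)ccc1O[Si](C(C)C)(C(C)C)C(C)C | intermediate
10 | (2S)-2-Ar-4-oxo-3,4-dihydro-2H-pyran-6-carbonyl chloride | CC(C)=CCc1cc([C@@H]2CC(=O)C=C(C(=O)Cl)O2)ccc1O[Si](C(C)C)(C(C)C)C(C)C | intermediate (not isolated)
11 | 2-diazo-1-[(2S)-2-Ar-4-oxo-3,4-dihydro-2H-pyran-6-yl]ethan-1-one | CC(C)=CCc1cc([C@@H]2CC(=O)C=C(C(=O)C=[N+]=[N-])O2)ccc1O[Si](C(C)C)(C(C)C)C(C)C | intermediate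
12 | ethyl 4-methylpent-3-enoate | CCOC(=O)CC=C(C)C | starting material
13 | lithium 1,1-dibromo-5-methylhexa-1,4-dien-2-olate | [Li+].CC(C)=CCC([O-])=C(Br)Br | intermediate (not isolated)
14 | lithium 5-methylhex-4-en-1-yn-1-olate | [Li+].CC(C)=CCC#C[O-] | intermediate (not isolated)
15 | triisopropyl[(5-methylhex-4-en-1-yn-1-yl)oxy]silane | CC(C)=CCC#CO[Si](C(C)C)(C(C)C)C(C)C | intermediate
16 | 2-[(2S)-2-Ar-4-oxo-3,4-dihydro-2H-pyran-6-yl]ethen-1-one (vinylketene) | CC(C)=CCc1cc([C@@H]2CC(=O)C=C(C=C=O)O2)ccc1O[Si](C(C)C)(C(C)C)C(C)C | intermediate (not isolated)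
17 | 4-[(2S)-2-Ar-4-oxo-3,4-dihydro-2H-pyran-6-yl]-2-(3-methylbut-2-enyl)-3-(triisopropylsilyloxy)cyclobut-2-en-1-one, both epimers at the ring CH | CC(C)=CCc1cc([C@@H]2CC(=O)C=C(C3C(=O)C(CC=C(C)C)=C3O[Si](C(C)C)(C(C)C)C(C)C)O2)ccc1O[Si](C(C)C)(C(C)C)C(C)C | intermediate (not isolated)
18 | (3E)-4-[(2S)-2-Ar-4-oxo-3,4-dihydro-2H-pyran-6-yl]-2-(3-methylbut-2-enyl)-3-(triisopropylsilyloxy)buta-1,3-dien-1-one (dienylketene) | CC(C)=CCc1cc([C@@H]2CC(=O)C=C(/C=C(O[Si](C(C)C)(C(C)C)C(C)C)\C(CC=C(C)C)=C=O)O2)ccc1O[Si](C(C)C)(C(C)C)C(C)C | intermediate (not isolated)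
19 | (2S)-2-Ar-6-(3-methylbut-2-enyl)-7-(triisopropylsilyloxy)-2,3-dihydro-4H-chromene-4,5(4aH)-dione, both epimers at C4a (keto tautomer of 20) | CC(C)=CCc1cc([C@@H]2CC(=O)C3C(=O)C(CC=C(C)C)=C(O[Si](C(C)C)(C(C)C)C(C)C)C=C3O2)ccc1O[Si](C(C)C)(C(C)C)C(C)C | intermediate (not isolated)
20 | (2S)-2-Ar-5-hydroxy-6-(3-methylbut-2-enyl)-7-(triisopropylsilyloxy)-2,3-dihydro-4H-chromen-4-one | CC(C)=CCc1cc([C@@H]2CC(=O)c3c(cc(O[Si](C(C)C)(C(C)C)C(C)C)c(CC=C(C)C)c3O)O2)ccc1O[Si](C(C)C)(C(C)C)C(C)C | intermediate
21 | (2S)-5,7-dihydroxy-2-[4-hydroxy-3-(3-methylbut-2-enyl)phenyl]-6-(3-methylbut-2-enyl)-2,3-dihydro-4H-chromen-4-one | CC(C)=CCc1cc([C@@H]2CC(=O)c3c(cc(O)c(CC=C(C)C)c3O)O2)ccc1O | target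

## Step count and least certain steps

Total: 9 steps. Longest linear sequence: 7 steps (steps 1, 2, 4, 5, 6, 8, 9, from 1). Steps 3 and 7 prepare the two side components 6 and 15.

**Step 8 (key step).**
- What may go wrong: light may be absorbed by the ring C enone or by 17, leading to enone cycloadditions. The keto carbene may be trapped by the alkyne before it rearranges. Ketene 16 may dimerise or be hydrated. The thermal opening of 17 may be incomplete.
- Fallback: generate 16 without light, setting out from 11 and returning at 20. Silver-promoted Wolff rearrangement in the dark (PhCO2Ag cat., Et3N, THF/H2O, rt) should give [(2S)-2-Ar-4-oxo-3,4-dihydro-2H-pyran-6-yl]acetic acid F1. The chloroenamine of step 6 should convert it into [(2S)-2-Ar-4-oxo-3,4-dihydro-2H-pyran-6-yl]acetyl chloride F2. Slow addition of F2 to 15 and Et3N in toluene at rt should give 16 by dehydrochlorination, and warming to 80 °C should carry it through 17, 18 and 19 to 20. This is the known ketene/siloxyalkyne route to resorcinols.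

**Step 4.**
- What may go wrong: turnover or facial selectivity may be poor, because diene 6 is made less nucleophilic by its ester and aldehyde 4 is electron-rich. Elimination of the benzylic hydroxyl during cyclodehydration would return racemic material by re-addition.
- Fallback: reagent-controlled allylation, setting out from 4 and returning at 7 and 8. Addition of (−)-Ipc2B(allyl) (Et2O, −78 °C; NaOH, H2O2) should give (1S)-1-Ar-but-3-en-1-ol F3. Silylation (Et3SiCl, imidazole) should give triethyl{[(1S)-1-Ar-but-3-en-1-yl]oxy}silane F4. Wacker oxidation of the terminal alkene (PdCl2 cat., CuCl, O2, DMF/H2O), which should leave the trisubstituted prenyl alkene alone, should give (4S)-4-Ar-4-(triethylsilyloxy)butan-2-one F5. Claisen condensation at the methyl group (LiN(SiMe3)2, THF, −78 °C; diethyl oxalate) should give ethyl (6S)-6-Ar-2,4-dioxo-6-(triethylsilyloxy)hexanoate F6. PPTS in EtOH should remove the silyl group to give 7, which closes to 8 as in step 4.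

**Step 6.**
- What may go wrong: diazomethane may add as a dipole to the electron-poor C5=C6 bond of the pyranone. The diazo ketone may be converted into the chloromethyl ketone if HCl is not scavenged.
- Fallback: detrifluoroacetylative diazo transfer, setting out from 10 and returning at 11. Palladium-catalysed acylation of a methylzinc reagent (MeZnCl, Pd(PPh3)4 cat., THF, 0 °C) should give (2S)-6-acetyl-2-Ar-2,3-dihydro-4H-pyran-4-one F7. Its acetyl group should be the kinetically and thermodynamically preferred enolisation site, because C4 is a vinylogous ester carbonyl. Trifluoroacetylation (LiN(SiMe3)2, THF, −78 °C; CF3CO2CH2CF3) should give 1-[(2S)-2-Ar-4-oxo-3,4-dihydro-2H-pyran-6-yl]-4,4,4-trifluorobutane-1,3-dione F8. Diazo transfer with loss of the trifluoroacetyl group (MsN3, Et3N, H2O, MeCN, rt) should give 11.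

**Step 7.**
- What may go wrong: the carbenoid or the amide base may deprotonate the β,γ-unsaturated ester at its doubly activated α-position, which loses material by deconjugation. Excess alkyllithium may isomerise the skipped enyne of the ynolate.
- Fallback: oxidation of an acetylide, setting out from 2 and returning at 14 and 15. Copper-catalysed coupling (HC≡CMgBr, CuCl cat., THF) should give 5-methylhex-4-en-1-yne F9. Deprotonation (n-BuLi, THF, −78 °C) and oxidation with t-BuOOLi (from t-BuOOH and LiN(SiMe3)2, −78 to 0 °C) should give ynolate 14. O-silylation with TIPSOTf at −78 °C should give 15.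

## Further compounds

F1 | step 8 | [(2S)-2-Ar-4-oxo-3,4-dihydro-2H-pyran-6-yl]acetic acid | CC(C)=CCc1cc([C@@H]2CC(=O)C=C(CC(=O)O)O2)ccc1O[Si](C(C)C)(C(C)C)C(C)C
F2 | step 8 | [(2S)-2-Ar-4-oxo-3,4-dihydro-2H-pyran-6-yl]acetyl chloride | CC(C)=CCc1cc([C@@H]2CC(=O)C=C(CC(=O)Cl)O2)ccc1O[Si](C(C)C)(C(C)C)C(C)C
F3 | step 4 | (1S)-1-Ar-but-3-en-1-ol | CC(C)=CCc1cc([C@@H](O)CC=C)ccc1O[Si](C(C)C)(C(C)C)C(C)C
F4 | step 4 | triethyl{[(1S)-1-Ar-but-3-en-1-yl]oxy}silane | CC(C)=CCc1cc([C@@H](O[Si](CC)(CC)CC)CC=C)ccc1O[Si](C(C)C)(C(C)C)C(C)C
F5 | step 4 | (4S)-4-Ar-4-(triethylsilyloxy)butan-2-one | CC(C)=CCc1cc([C@@H](O[Si](CC)(CC)CC)CC(C)=O)ccc1O[Si](C(C)C)(C(C)C)C(C)C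
F6 | step 4 | ethyl (6S)-6-Ar-2,4-dioxo-6-(triethylsilyloxy)hexanoate | CC(C)=CCc1cc([C@@H](O[Si](CC)(CC)CC)CC(=O)CC(=O)C(=O)OCC)ccc1O[Si](C(C)C)(C(C)C)C(C)C
F7 | step 6 | (2S)-6-acetyl-2-Ar-2,3-dihydro-4H-pyran-4-one | CC(C)=CCc1cc([C@@H]2CC(=O)C=C(C(C)=O)O2)ccc1O[Si](C(C)C)(C(C)C)C(C)C
F8 | step 6 | 1-[(2S)-2-Ar-4-oxo-3,4-dihydro-2H-pyran-6-yl]-4,4,4-trifluorobutane-1,3-dione | CC(C)=CCc1cc([C@@H]2CC(=O)C=C(C(=O)CC(=O)C(F)(F)F)O2)ccc1O[Si](C(C)C)(C(C)C)C(C)C
F9 | step 7 | 5-methylhex-4-en-1-yne | CC(C)=CCC#C
A1 | alternative 1 | (2S)-5-hydroxy-2-[4-hydroxy-3-(3-methylbut-2-enyl)phenyl]-7-(methoxymethoxy)-6-(3-methylbut-2-enyl)-2,3-dihydro-4H-chromen-4-one | CC(C)=CCc1cc([C@@H]2CC(=O)c3c(cc(OCOC)c(CC=C(C)C)c3O)O2)ccc1O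
A2 | alternative 1 | (2S)-7-(methoxymethoxy)-5-(2-methylbut-3-en-2-yloxy)-2-[4-(2-methylbut-3-en-2-yloxy)phenyl]-2,3-dihydro-4H-chromen-4-one | C=CC(C)(C)Oc1ccc([C@@H]2CC(=O)c3c(cc(OCOC)cc3OC(C)(C)C=C)O2)cc1
A3 | alternative 2 | (2S)-4-methoxy-5,7-bis(tert-butyldimethylsilyloxy)-6-(3-methylbut-2-enyl)-2-[4-(tert-butyldimethylsilyloxy)-3-(3-methylbut-2-enyl)phenyl]chroman, C4 undefined | CC(C)=CCc1cc([C@@H]2CC(OC)c3c(cc(O[Si](C)(C)C(C)(C)C)c(CC=C(C)C)c3O[Si](C)(C)C(C)(C)C)O2)ccc1O[Si](C)(C)C(C)(C)C
A4 | alternative 2 | 2,4-bis(tert-butyldimethylsilyloxy)-6-hydroxy-3-(3-methylbut-2-enyl)benzaldehyde | O=Cc1c(O)cc(O[Si](C)(C)C(C)(C)C)c(CC=C(C)C)c1O[Si](C)(C)C(C)(C)C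
A5 | alternative 2 | tert-butyl[4-ethenyl-2-(3-methylbut-2-enyl)phenoxy]dimethylsilane | C=Cc1ccc(O[Si](C)(C)C(C)(C)C)c(CC=C(C)C)c1
A6 | alternative 2 | 3,5-bis(tert-butyldimethylsilyloxy)-6-(methoxymethylidene)-4-(3-methylbut-2-enyl)cyclohexa-2,4-dien-1-one (methoxy ortho-quinone methide) | COC=C1C(=O)C=C(O[Si](C)(C)C(C)(C)C)C(CC=C(C)C)=C1O[Si](C)(C)C(C)(C)C
A7 | alternative 3 | (2S)-5,7-bis(methoxymethoxy)-2-[4-(methoxymethoxy)-3-(3-methylbut-2-enyl)phenyl]-6-(3-methylbut-2-enyl)-2,3-dihydro-4H-chromen-4-one | CC(C)=CCc1cc([C@@H]2CC(=O)c3c(cc(OCOC)c(CC=C(C)C)c3OCOC)O2)ccc1OCOC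
A8 | alternative 3 | 3,5-bis(methoxymethoxy)-4-(3-methylbut-2-enyl)-2-(trimethylsilyl)phenyl trifluoromethanesulfonate | COCOc1cc(OS(=O)(=O)C(F)(F)F)c([Si](C)(C)C)c(OCOC)c1CC=C(C)C
A9 | alternative 3 | methyl (3S)-3-hydroxy-3-[4-(methoxymethoxy)-3-(3-methylbut-2-enyl)phenyl]propanoate | CC(C)=CCc1cc([C@@H](O)CC(=O)OC)ccc1OCOC
A10 | alternative 3 | 3,5-bis(methoxymethoxy)-4-(3-methylbut-2-enyl)benzyne (aryne between the future C4a and C8a) | COCOC1=CC#CC(OCOC)=C1CC=C(C)C
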